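All runs stem from a simulated flask for substances that don't exist.

The coupling partner, as I read the runs, reacts twice, first with substrate to mono adduct, then with mono adduct to double product, so I carry one constant for the second coupling.

common to all: substrate 18 mM
- gamma: coupling partner 19 mM; run made earlier
- epsilon: coupling partner 26 mM; run made earlier
- eta: coupling partner 42 mM; run made earlier
- south: coupling partner 18.0 mM; time 5.0 h
- east: coupling partner 45.0 mM; time 5.0 h

| run | time / h | double product / % | mono adduct / % | substrate / % |
|---|---|---|---|---|
| gamma | 0.500 | 5 | 38 | 16 |
| gamma | 1.00 | 7 | 47 | 16 |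
| gamma | 1.50 | 10 | 52 | 10 |
| gamma | 2.00 | 13 | 54 | 10 |
| gamma | 2.50 | 14 | 55 | 7 |
| epsilon | 0.200 | 4 | 33 | 23 |
| epsilon | 0.417 | 2 | 42 | 11 |
| epsilon | 0.667 | 6 | 47 | 12 |
| epsilon | 1.33 | 14 | 54 | 7 |
| epsilon | 2.50 | 24 | 55 | 5 |
| eta | 0.200 | 2 | 44 | 13 |
| eta | 0.417 | 7 | 50 | 10 |
| eta | 0.667 | 19 | 57 | 7 |
| eta | 1.33 | 32 | 52 | 3 |
| eta | 2.50 | 53 | 45 | 0 |

(readings scatter by 1.5 percentage points)



* which of these there is most of at the end, counted by the substrate in it, south (substrate / mono adduct / double product)
* which of these there is most of at the end, counted by the substrate in it, east (substrate / mono adduct / double product)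
* the largest of these amounts at the end, in percent of the substrate charged, south
* the largest of these amounts at the end, in percent of the substrate charged, east

Step 1. In eta, double product rises from 32 % to 53 % between 1.33 h and 2.50 h. With c(coupling partner) held at its charge, rate over c(coupling partner) times mono adduct share gives 0.00881 mM⁻¹ h⁻¹.

Step 2. But that charge is partly consumed. Mono adduct holds one coupling partner and double product two, so, assuming the unseen share of the balance holds none, c(coupling partner) is the charge minus c(substrate charged) times (mono adduct + 2 double product). Put back, this gives 0.0206 mM⁻¹ h⁻¹ in eta and 0.0168 mM⁻¹ h⁻¹ in epsilon. Their mean, 0.0187 mM⁻¹ h⁻¹, is my second-coupling constant kD, the share of substrate turned into double product per hour, per mM of coupling partner, per unit share of mono adduct. It is a reading, with the scatter of its readings.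

Step 3. For east I start from eta's last reading with east's charge, so c(coupling partner) is 17.8 mM. Holding this and mono adduct gives double product 90.5 % at the end. Objection: both fall. Using means with that end gives 70.7 %, and once more 80.4 %. I take the middle, 75.6 %.

Step 4. In south, the likely limiting reagent is the coupling partner. Starting from gamma's last reading with south's charge, c(coupling partner) is 3.06 mM. Objection: the rest outside both products, 31.0 %, also takes coupling partner and feeds mono adduct. Gamma's fall of that rest gives a drain constant of 0.0403 mM⁻¹ h⁻¹. Assuming an end c(coupling partner) of zero returns 1.56 mM; putting that back returns 0.835 mM. With their middle, I get double product 19.5 % and mono adduct 55.5 %.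

Step 5. The forecast, which reads south as “partner starves”, says mono adduct at 56 % for south and double product at 78 % for east.

Step 6. South ends with mono adduct at 56.4 %, east with double product at 77.0 %.

    substrate + coupling partner → mono adduct + by-product (k = 3.06 M⁻¹ min⁻¹)
    coupling partner + mono adduct → double product + by-product (k = 0.309 M⁻¹ min⁻¹)
    crystals ⇌ by-product, rate k3*(cs3 - [by-product]) while solid is left; crystals form when [by-product] > cs3 (solubility = 8.90 mM, k = 2.05 min⁻¹)
    substrate ⇌ dormant form (K = 2.33, k = 0.146 min⁻¹)

On east, kD with east's own mean concentrations from 2.50 h to 5.00 h gives a rise of 22.6 %, and east rises 22 percentage points. The neighbouring flask is south with 31 mM of coupling partner. Interpolating between epsilon and eta at 2.50 h gives double product 33.1 % and mono adduct 51.9 %. Taking the neighbour's end values for the means, kD gives 49.8 %. The neighbouring flask ends with double product at 49.5 %.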